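The retrosynthesis first removes the O5 methyl and the two O-silyl groups, then cuts the C6–CH2 bond of the prenyl group together with the C3'–CH= and O2'–CMe2 bonds of ring D. This leads back to an isoflavan carrying a 1,1-dimethylallyl group on O5 and a 1,1-dimethylpropargyl group on O2'.
The cut is possible because each of these ether oxygens has only one unsubstituted ortho carbon: C6 for O5 on ring A (C4a belongs to ring C) and C3' for O2' on ring B (C1' bears C3).
Further back, the O5–allyl bond, the O1–C2 bond of ring C and the C3–C4 bond are cut, giving a ring B arylacetic acid (from 2,4-dihydroxybenzaldehyde) and a symmetric ring A benzylic bromide (from 2,4,6-trihydroxybenzaldehyde).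
Forward: the two arenes are joined at C3–C4, ring C closes by O1–C2 etherification, O5 is etherified, the prenyl group and ring D arise together on heating, and O-methylation and desilylation finish the route.
The only stereocentre, C3 (R), is set by alkylation of an (R)-4-benzyloxazolidin-2-one imide and is not touched afterwards.

Key step: step 16

Assumption: one equivalent of the bulky silyl chloride is taken to react first at the 4-hydroxyl of 2,4,6-trihydroxybenzaldehyde, the only hydroxyl not flanked by the formyl group; isoflavan numbering (O1, C2–C4, C4a, C5–C8, C8a, primed ring B) is used throughout.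

Step 1
Reactants: 1 2,4-dihydroxybenzaldehyde
Product: 2 2-hydroxy-4-(triisopropylsilyloxy)benzaldehyde
Conditions: i-Pr3SiCl (1.05 equiv), imidazole, CH2Cl2, 0 °C → rt
Reagents that add atoms: chlorotriisopropylsilane, CC(C)[Si](Cl)(C(C)C)C(C)C
Why: Imidazole-mediated O-silylation should take the 4-hydroxyl only, because the 2-hydroxyl is hydrogen-bonded to the formyl group and more hindered.

Step 2
Reactants: 2 2-hydroxy-4-(triisopropylsilyloxy)benzaldehyde; 3 3-chloro-3-methylbut-1-yne
Product: 4 2-(2-methylbut-3-yn-2-yloxy)-4-(triisopropylsilyloxy)benzaldehyde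
Conditions: 3 (1.5 equiv), DBU, CuCl2·2H2O (1 mol %), MeCN, 0 °C
Reagents that add atoms: 3-chloro-3-methylbut-1-yne (compound 3), C#CC(C)(C)Cl
Why: Copper-catalysed O-alkylation of phenols with tertiary propargylic chlorides is the standard route to aryl 1,1-dimethylpropargyl ethers and runs at 0 °C, far below the temperature at which the new ether would rearrange.

Step 3
Reactants: 4 2-(2-methylbut-3-yn-2-yloxy)-4-(triisopropylsilyloxy)benzaldehyde
Product: 5 1-(2-methoxyvinyl)-2-(2-methylbut-3-yn-2-yloxy)-4-(triisopropylsilyloxy)benzene (E/Z mixture)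
Conditions: MeOCH2PPh3Cl, KOt-Bu, THF, 0 °C; then 4, 0 °C → rt
Reagents that add atoms: (methoxymethyl)triphenylphosphonium chloride, COC[P+](c1ccccc1)(c1ccccc1)c1ccccc1.[Cl-]
Why: Wittig olefination with the preformed methoxymethylene ylide adds the one carbon needed for the arylacetic acid, and no free base meets the aldehyde or the alkyne.

Step 4
Reactants: 5 1-(2-methoxyvinyl)-2-(2-methylbut-3-yn-2-yloxy)-4-(triisopropylsilyloxy)benzene
Product: 7 [2-(2-methylbut-3-yn-2-yloxy)-4-(triisopropylsilyloxy)phenyl]acetic acid, via arylacetaldehyde 6 (not isolated)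
Conditions: 2 M HCl (cat.), THF/H2O, 40 °C; then t-BuOH, 2-methyl-2-butene, NaH2PO4, NaClO2, 0 °C → rt
Reagents that add atoms: water, O; sodium chlorite, [Na+].[O-]Cl=O
Why: Acid-catalysed enol ether hydrolysis gives the labile arylacetaldehyde, which is oxidised at once in the same flask by Pinnick chlorite oxidation at its usual buffered acidic pH, with 2-methyl-2-butene trapping hypochlorous acid so that the electron-rich ring and the alkyne are spared.

Step 5
Reactants: 7 [2-(2-methylbut-3-yn-2-yloxy)-4-(triisopropylsilyloxy)phenyl]acetic acid; 8 (R)-4-benzyloxazolidin-2-one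
Product: 10 (R)-4-benzyl-3-{[2-(2-methylbut-3-yn-2-yloxy)-4-(triisopropylsilyloxy)phenyl]acetyl}oxazolidin-2-one, via mixed pivalic anhydride 9 (not isolated)
Conditions: t-BuCOCl, Et3N, THF, −20 °C; then 8, LiCl, −20 °C → rt
Reagents that add atoms: (R)-4-benzyloxazolidin-2-one (compound 8), O=C1N[C@H](Cc2ccccc2)CO1; pivaloyl chloride, CC(C)(C)C(Cl)=O (its atoms stay only in intermediate 9)
Why: Mixed-anhydride N-acylation of the oxazolidinone with LiCl and Et3N needs no strong base, so the terminal alkyne is not metalated.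

Step 6
Reactants: 11 2,4,6-trihydroxybenzaldehyde
Product: 12 2,6-dihydroxy-4-(triisopropylsilyloxy)benzaldehyde
Conditions: i-Pr3SiCl (1.0 equiv), imidazole, DMF/CH2Cl2, −20 → 0 °C
Reagents that add atoms: chlorotriisopropylsilane, CC(C)[Si](Cl)(C(C)C)C(C)C
Why: Imidazole-mediated silylation with one equivalent of a bulky silyl chloride should favour the 4-hydroxyl, the only one not next to the formyl group, and it leaves the ring symmetric for the later ring closure.

Step 7
Reactants: 12 2,6-dihydroxy-4-(triisopropylsilyloxy)benzaldehyde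
Product: 13 2,6-bis(methoxymethoxy)-4-(triisopropylsilyloxy)benzaldehyde
Conditions: MeOCH2Cl (excess), i-Pr2NEt, DMAP (cat.), CH2Cl2, 0 → 40 °C
Reagents that add atoms: chloromethyl methyl ether, COCCl
Why: Amine-mediated O-alkylation with the reactive chloromethyl ether protects both ortho phenols as MOM acetals; DMAP and gentle warming drive the second, hydrogen-bonded hydroxyl, and the base is too weak to disturb the aryl silyl ether.

Step 8
Reactants: 13 2,6-bis(methoxymethoxy)-4-(triisopropylsilyloxy)benzaldehyde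
Product: 14 [2,6-bis(methoxymethoxy)-4-(triisopropylsilyloxy)phenyl]methanol
Conditions: NaBH4, THF/MeOH, 0 °C
Reagents that add atoms: none
Why: Borohydride reduction of the aldehyde to the benzylic alcohol is fast at 0 °C and leaves acetals and the silyl ether alone.

Step 9
Reactants: 14 [2,6-bis(methoxymethoxy)-4-(triisopropylsilyloxy)phenyl]methanol
Product: 16 2-(bromomethyl)-1,3-bis(methoxymethoxy)-5-(triisopropylsilyloxy)benzene, via benzylic mesylate 15 (not isolated)
Conditions: MsCl, Et3N, THF, −20 °C; then LiBr, 0 °C; used at once without chromatography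
Reagents that add atoms: lithium bromide, [Li+].[Br-]; methanesulfonyl chloride, CS(=O)(=O)Cl (its atoms stay only in intermediate 15)
Why: Mesylation followed by bromide displacement (Finkelstein-type exchange) makes the benzylic bromide without acid, so the MOM acetals survive.

Step 10
Reactants: 10 (R)-4-benzyl-3-{[2-(2-methylbut-3-yn-2-yloxy)-4-(triisopropylsilyloxy)phenyl]acetyl}oxazolidin-2-one; 16 2-(bromomethyl)-1,3-bis(methoxymethoxy)-5-(triisopropylsilyloxy)benzene
Product: 18 (R)-4-benzyl-3-{(2R)-3-[2,6-bis(methoxymethoxy)-4-(triisopropylsilyloxy)phenyl]-2-[2-(2-methylbut-3-yn-2-yloxy)-4-(triisopropylsilyloxy)phenyl]propanoyl}oxazolidin-2-one, via sodium Z-enolate 17 (not isolated)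
Conditions: NaN(SiMe3)2 (1.05 equiv), THF, −78 °C; then 16, −78 → −40 °C; AcOH quench at −78 °C
Reagents that add atoms: sodium bis(trimethylsilyl)amide, C[Si](C)(C)[N-][Si](C)(C)C.[Na+] (sodium stays only in intermediate 17)
Why: Evans asymmetric alkylation, in which the sodium-chelated Z-enolate is attacked by the benzylic bromide on the face away from the benzyl group of the (R)-auxiliary, sets C3 as R; one equivalent of amide base removes only the imide α-proton and not the alkyne proton.

Step 11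
Reactants: 18 the alkylated imide
Product: 19 (2R)-3-[2,6-bis(methoxymethoxy)-4-(triisopropylsilyloxy)phenyl]-2-[2-(2-methylbut-3-yn-2-yloxy)-4-(triisopropylsilyloxy)phenyl]propan-1-ol
Conditions: LiBH4, MeOH (1 equiv), Et2O/THF, 0 °C
Reagents that add atoms: none
Why: Reductive cleavage of the N-acyl oxazolidinone by LiBH4 gives the primary alcohol without enolisation, so the benzylic stereocentre is kept and the auxiliary can be recovered.

Step 12
Reactants: 19 the bis-MOM alcohol
Product: 20 2-{(2R)-3-hydroxy-2-[2-(2-methylbut-3-yn-2-yloxy)-4-(triisopropylsilyloxy)phenyl]propyl}-5-(triisopropylsilyloxy)benzene-1,3-diol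
Conditions: conc. HCl (cat.), MeOH/THF, 45 °C
Reagents that add atoms: none
Why: Acid-catalysed transacetalisation to methanol removes phenolic MOM groups under conditions that aryl triisopropylsilyl ethers and the aryl tertiary propargyl ether should tolerate.

Step 13
Reactants: 20 the resorcinol alcohol
Product: 21 (3R)-3-[2-(2-methylbut-3-yn-2-yloxy)-4-(triisopropylsilyloxy)phenyl]-7-(triisopropylsilyloxy)chroman-5-ol
Conditions: PPh3, DIAD, THF (0.02 M), 0 °C → rt
Reagents that add atoms: none
Why: Intramolecular Mitsunobu etherification closes ring C by 6-exo-tet displacement of the activated primary alcohol; the two phenols are interchangeable by rotation of the symmetric arene, so either gives the same chroman, and the stereocentre is not at the reacting carbon.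

Step 14
Reactants: 22 2-methylbut-3-en-2-ol
Product: 24 tert-butyl 2-methylbut-3-en-2-yl carbonate, via lithium alkoxide 23 (not isolated)
Conditions: n-BuLi, THF, −78 → 0 °C; then Boc2O, 0 °C → rt
Reagents that add atoms: di-tert-butyl dicarbonate, CC(C)(C)OC(=O)OC(=O)OC(C)(C)C; n-butyllithium, [Li]CCCC (lithium stays only in intermediate 23)
Why: Acylation of the tertiary lithium alkoxide with the dicarbonate is the usual way to tertiary allylic tert-butyl carbonates.

Step 15
Reactants: 21 the chroman-5-ol; 24 tert-butyl 2-methylbut-3-en-2-yl carbonate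
Product: 25 (3R)-5-(2-methylbut-3-en-2-yloxy)-3-[2-(2-methylbut-3-yn-2-yloxy)-4-(triisopropylsilyloxy)phenyl]-7-(triisopropylsilyloxy)chroman
Conditions: 24 (2 equiv), Pd(PPh3)4 (5 mol %), THF, 0 °C
Reagents that add atoms: tert-butyl 2-methylbut-3-en-2-yl carbonate (compound 24), CC(C)(C)OC(=O)OC(C)(C)C=C
Why: Tsuji–Trost O-allylation, in which zerovalent palladium ionises the carbonate to a 1,1-dimethylallyl complex and (after loss of CO2) tert-butoxide, and the phenoxide attacks the more substituted allyl terminus under kinetic control at low temperature to give the tertiary ether.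

Step 16
Reactants: 25 the 5-O-(1,1-dimethylallyl) 2'-O-(1,1-dimethylpropargyl) isoflavan
Product: 29 (3R)-3-[2,2-dimethyl-5-(triisopropylsilyloxy)-2H-chromen-8-yl]-6-(3-methylbut-2-en-1-yl)-7-(triisopropylsilyloxy)chroman-5-ol, via prenylphenol 26 (not isolated), via allenylphenol 27 (not isolated), via ortho-quinone methide 28 (not isolated)
Conditions: PhNEt2 (degassed), 120 → 180 °C, sealed tube
Reagents that add atoms: none
Why: The 1,1-dimethylallyl ether undergoes a chair-like aromatic Claisen [3,3] shift to C6 and the dienone enolises to prenylphenol 26. As the temperature rises, the 1,1-dimethylpropargyl ether undergoes the propargyl Claisen [3,3] shift to C3' and enolises to allenylphenol 27, and a 1,5-hydrogen shift from the 2'-hydroxyl to the central allene carbon gives ortho-quinone methide 28. Ring D then closes by thermal oxa-6π electrocyclisation, which forms the O2'–CMe2 bond of the 2H-pyran. The closest known reactions are the aromatic Claisen rearrangement of aryl 1,1-dimethylallyl ethers to ortho-prenylphenols and the thermal conversion of aryl 1,1-dimethylpropargyl ethers into 2,2-dimethyl-2H-chromenes. No stereocentre is created, and C3 lies away from all reacting atoms, so its R configuration is carried through. Only regioselectivity is needed and the substrate fixes it: C6 is the sole free ortho carbon of O5, C3' the sole free ortho carbon of O2', the silyl groups on O7 and O4' cannot migrate, and the amine solvent buffers traces of acid that could ionise the allyl ether.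

Step 17
Reactants: 29 the 5-hydroxy-6-prenyl isoflavan with ring D
Product: 30 triisopropylsilyl-protected 5-O-methyl ether of 29
Conditions: MeI, K2CO3, acetone, 50 °C
Reagents that add atoms: iodomethane, CI
Why: Williamson O-methylation of the only free phenol; carbonate in acetone is mild enough for the aryl silyl ethers.

Step 18
Reactants: 30 the bis-silyl methyl ether
Product: 31 (3R)-3-(5-hydroxy-2,2-dimethyl-2H-chromen-8-yl)-5-methoxy-6-(3-methylbut-2-en-1-yl)chroman-7-ol (CNP0119857.1)
Conditions: Bu4NF, AcOH, THF, 0 °C → rt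
Reagents that add atoms: none
Why: Fluoride-induced cleavage of both aryl silyl ethers, buffered with acetic acid so that the electron-rich phenols are not kept as phenoxides, should release the target without touching the chromene or the prenyl group.

Compound list
1 | 2,4-dihydroxybenzaldehyde | O=Cc1ccc(O)cc1O | starting material
2 | 2-hydroxy-4-(triisopropylsilyloxy)benzaldehyde | O=Cc1ccc(O[Si](C(C)C)(C(C)C)C(C)C)cc1O | intermediate
3 | 3-chloro-3-methylbut-1-yne | C#CC(C)(C)Cl | starting material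
4 | 2-(2-methylbut-3-yn-2-yloxy)-4-(triisopropylsilyloxy)benzaldehyde | O=Cc1ccc(O[Si](C(C)C)(C(C)C)C(C)C)cc1OC(C)(C)C#C | intermediate
5 | 1-(2-methoxyvinyl)-2-(2-methylbut-3-yn-2-yloxy)-4-(triisopropylsilyloxy)benzene (E/Z mixture) | COC=Cc1ccc(O[Si](C(C)C)(C(C)C)C(C)C)cc1OC(C)(C)C#C | intermediate
6 | [2-(2-methylbut-3-yn-2-yloxy)-4-(triisopropylsilyloxy)phenyl]acetaldehyde (not isolated) | O=CCc1ccc(O[Si](C(C)C)(C(C)C)C(C)C)cc1OC(C)(C)C#C | intermediate
7 | [2-(2-methylbut-3-yn-2-yloxy)-4-(triisopropylsilyloxy)phenyl]acetic acid | OC(=O)Cc1ccc(O[Si](C(C)C)(C(C)C)C(C)C)cc1OC(C)(C)C#C | intermediate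
8 | (R)-4-benzyloxazolidin-2-one | O=C1N[C@H](Cc2ccccc2)CO1 | starting material
9 | mixed anhydride of acid 7 with pivalic acid (not isolated) | CC(C)(C)C(=O)OC(=O)Cc1ccc(O[Si](C(C)C)(C(C)C)C(C)C)cc1OC(C)(C)C#C | intermediate
10 | (R)-4-benzyl-3-{[2-(2-methylbut-3-yn-2-yloxy)-4-(triisopropylsilyloxy)phenyl]acetyl}oxazolidin-2-one | O=C(Cc1ccc(O[Si](C(C)C)(C(C)C)C(C)C)cc1OC(C)(C)C#C)N1[C@H](Cc2ccccc2)COC1=O | intermediate
11 | 2,4,6-trihydroxybenzaldehyde | O=Cc1c(O)cc(O)cc1O | starting material
12 | 2,6-dihydroxy-4-(triisopropylsilyloxy)benzaldehyde | O=Cc1c(O)cc(O[Si](C(C)C)(C(C)C)C(C)C)cc1O | intermediate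
13 | 2,6-bis(methoxymethoxy)-4-(triisopropylsilyloxy)benzaldehyde | O=Cc1c(OCOC)cc(O[Si](C(C)C)(C(C)C)C(C)C)cc1OCOC | intermediate
14 | [2,6-bis(methoxymethoxy)-4-(triisopropylsilyloxy)phenyl]methanol | OCc1c(OCOC)cc(O[Si](C(C)C)(C(C)C)C(C)C)cc1OCOC | intermediate
15 | 2,6-bis(methoxymethoxy)-4-(triisopropylsilyloxy)benzyl methanesulfonate (not isolated) | CS(=O)(=O)OCc1c(OCOC)cc(O[Si](C(C)C)(C(C)C)C(C)C)cc1OCOC | intermediate
16 | 2-(bromomethyl)-1,3-bis(methoxymethoxy)-5-(triisopropylsilyloxy)benzene | BrCc1c(OCOC)cc(O[Si](C(C)C)(C(C)C)C(C)C)cc1OCOC | intermediate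
17 | sodium (Z)-enolate of imide 10 (not isolated) | [Na+].[O-]/C(=C\c1ccc(O[Si](C(C)C)(C(C)C)C(C)C)cc1OC(C)(C)C#C)N1[C@H](Cc2ccccc2)COC1=O | intermediate
18 | (R)-4-benzyl-3-{(2R)-3-[2,6-bis(methoxymethoxy)-4-(triisopropylsilyloxy)phenyl]-2-[2-(2-methylbut-3-yn-2-yloxy)-4-(triisopropylsilyloxy)phenyl]propanoyl}oxazolidin-2-one | O=C([C@H](Cc1c(OCOC)cc(O[Si](C(C)C)(C(C)C)C(C)C)cc1OCOC)c1ccc(O[Si](C(C)C)(C(C)C)C(C)C)cc1OC(C)(C)C#C)N1[C@H](Cc2ccccc2)COC1=O | intermediate
19 | (2R)-3-[2,6-bis(methoxymethoxy)-4-(triisopropylsilyloxy)phenyl]-2-[2-(2-methylbut-3-yn-2-yloxy)-4-(triisopropylsilyloxy)phenyl]propan-1-ol | OC[C@H](Cc1c(OCOC)cc(O[Si](C(C)C)(C(C)C)C(C)C)cc1OCOC)c1ccc(O[Si](C(C)C)(C(C)C)C(C)C)cc1OC(C)(C)C#C | intermediate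
20 | 2-{(2R)-3-hydroxy-2-[2-(2-methylbut-3-yn-2-yloxy)-4-(triisopropylsilyloxy)phenyl]propyl}-5-(triisopropylsilyloxy)benzene-1,3-diol | OC[C@H](Cc1c(O)cc(O[Si](C(C)C)(C(C)C)C(C)C)cc1O)c1ccc(O[Si](C(C)C)(C(C)C)C(C)C)cc1OC(C)(C)C#C | intermediate
21 | (3R)-3-[2-(2-methylbut-3-yn-2-yloxy)-4-(triisopropylsilyloxy)phenyl]-7-(triisopropylsilyloxy)chroman-5-ol | Oc1cc(O[Si](C(C)C)(C(C)C)C(C)C)cc2c1C[C@H](c1ccc(O[Si](C(C)C)(C(C)C)C(C)C)cc1OC(C)(C)C#C)CO2 | intermediate
22 | 2-methylbut-3-en-2-ol | CC(C)(O)C=C | starting material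
23 | lithium 2-methylbut-3-en-2-olate (not isolated) | [Li+].[O-]C(C)(C)C=C | intermediate
24 | tert-butyl 2-methylbut-3-en-2-yl carbonate | CC(C)(C)OC(=O)OC(C)(C)C=C | intermediate
25 | (3R)-5-(2-methylbut-3-en-2-yloxy)-3-[2-(2-methylbut-3-yn-2-yloxy)-4-(triisopropylsilyloxy)phenyl]-7-(triisopropylsilyloxy)chroman | C=CC(C)(C)Oc1cc(O[Si](C(C)C)(C(C)C)C(C)C)cc2c1C[C@H](c1ccc(O[Si](C(C)C)(C(C)C)C(C)C)cc1OC(C)(C)C#C)CO2 | intermediate
26 | (3R)-6-(3-methylbut-2-en-1-yl)-3-[2-(2-methylbut-3-yn-2-yloxy)-4-(triisopropylsilyloxy)phenyl]-7-(triisopropylsilyloxy)chroman-5-ol (not isolated) | Oc1c(CC=C(C)C)c(O[Si](C(C)C)(C(C)C)C(C)C)cc2c1C[C@H](c1ccc(O[Si](C(C)C)(C(C)C)C(C)C)cc1OC(C)(C)C#C)CO2 | intermediate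
27 | (3R)-3-[2-hydroxy-3-(3-methylbuta-1,2-dien-1-yl)-4-(triisopropylsilyloxy)phenyl]-6-(3-methylbut-2-en-1-yl)-7-(triisopropylsilyloxy)chroman-5-ol (not isolated) | Oc1c(CC=C(C)C)c(O[Si](C(C)C)(C(C)C)C(C)C)cc2c1C[C@H](c1ccc(O[Si](C(C)C)(C(C)C)C(C)C)c(C=C=C(C)C)c1O)CO2 | intermediate
28 | ortho-quinone methide from 27: ring B as 6-(3-methylbut-2-enylidene)cyclohexa-2,4-dien-1-one with the chromanyl group at C2 and the silyloxy group at C5 (not isolated) | Oc1c(CC=C(C)C)c(O[Si](C(C)C)(C(C)C)C(C)C)cc2c1C[C@H](C1=CC=C(O[Si](C(C)C)(C(C)C)C(C)C)C(=CC=C(C)C)C1=O)CO2 | intermediate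
29 | (3R)-3-[2,2-dimethyl-5-(triisopropylsilyloxy)-2H-chromen-8-yl]-6-(3-methylbut-2-en-1-yl)-7-(triisopropylsilyloxy)chroman-5-ol | Oc1c(CC=C(C)C)c(O[Si](C(C)C)(C(C)C)C(C)C)cc2c1C[C@H](c1ccc(O[Si](C(C)C)(C(C)C)C(C)C)c3c1OC(C)(C)C=C3)CO2 | intermediate
30 | (3R)-3-[2,2-dimethyl-5-(triisopropylsilyloxy)-2H-chromen-8-yl]-5-methoxy-6-(3-methylbut-2-en-1-yl)-7-(triisopropylsilyloxy)chroman | COc1c(CC=C(C)C)c(O[Si](C(C)C)(C(C)C)C(C)C)cc2c1C[C@H](c1ccc(O[Si](C(C)C)(C(C)C)C(C)C)c3c1OC(C)(C)C=C3)CO2 | intermediate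
31 | (3R)-3-(5-hydroxy-2,2-dimethyl-2H-chromen-8-yl)-5-methoxy-6-(3-methylbut-2-en-1-yl)chroman-7-ol | COc1c(CC=C(C)C)c(O)cc2c1C[C@H](c1ccc(O)c3c1OC(C)(C)C=C3)CO2 | target

Total step count: 18. Longest linear sequence: 13 steps (steps 1–5, 10–13, 15–18), from 2,4-dihydroxybenzaldehyde.

Steps most likely to fail

Step 10. The 2,4,6-trioxygenated benzylic bromide may ionise and alkylate its own ring, or hydrolyse, before it meets the enolate. Excess base may also exchange the doubly activated α-proton of the product and erode the configuration at C3. The fallback avoids the benzylic halide. It sets out from acid 7 and aldehyde 13. Acid 7 is acylated as in step 5, but onto (S)-4-benzyloxazolidin-2-one, to give (S)-4-benzyl-3-{[2-(2-methylbut-3-yn-2-yloxy)-4-(triisopropylsilyloxy)phenyl]acetyl}oxazolidin-2-one F1. Its dibutylboron enolate (Bu2BOTf, i-Pr2NEt, CH2Cl2, −78 °C) adds to aldehyde 13 in an auxiliary-controlled syn-aldol reaction to give the (2S,3S)-β-hydroxy imide F2. The enantiomeric auxiliary is needed because the aldol electrophile enters on the enolate face opposite to the one used in alkylation. Ionic hydrogenation of the very electron-rich benzylic alcohol (Et3SiH, CF3CO2H, CH2Cl2, −40 °C) then removes the hydroxyl to give the (2R)-imide F3, and LiBH4 reduction as in step 11 returns the route at alcohol 19.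

Step 15. The hindered, electron-rich phenoxide may attack the unsubstituted allyl terminus or react through ring carbon instead of oxygen, and the tertiary ether may re-ionise on the catalyst and drift to the linear prenyl ether. The fallback builds the 1,1-dimethylallyl ether without an allyl–palladium intermediate. It sets out from phenol 21, which is alkylated with ethyl 2-bromo-2-methylpropanoate (K2CO3, MeCN, 60 °C) to give the ethyl 2-aryloxy-2-methylpropanoate F4. Reduction with i-Bu2AlH (CH2Cl2, −78 °C) gives the 2-aryloxy-2-methylpropanal F5, and Wittig methylenation (Ph3PCH3Br, KOt-Bu, THF, 0 °C) returns the route at ether 25.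

Step 16. At the temperature the propargyl ether needs, the tertiary allyl ether may fragment to the phenol and isoprene, and the freed 5-hydroxyl may add across the new prenyl double bond during long heating. The fallback runs the two sigmatropic shifts separately, so the free 5-hydroxyl is never heated strongly. It sets out from 25. Catalysis by Eu(fod)3 (fod = 6,6,7,7,8,8,8-heptafluoro-2,2-dimethyloctane-3,5-dionate) in CHCl3 at 50 °C should move only the allyl group and give prenylphenol 26, now isolated. Methylation (MeI, K2CO3, acetone) gives the 5-methoxy-6-prenyl 2'-O-(1,1-dimethylpropargyl) isoflavan F6, and heating in PhNEt2 at 180 °C then carries out the propargyl Claisen shift and ring D closure, returning the route at methyl ether 30.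

Further compounds
F1 | step 10 | (S)-4-benzyl-3-{[2-(2-methylbut-3-yn-2-yloxy)-4-(triisopropylsilyloxy)phenyl]acetyl}oxazolidin-2-one | O=C(Cc1ccc(O[Si](C(C)C)(C(C)C)C(C)C)cc1OC(C)(C)C#C)N1[C@@H](Cc2ccccc2)COC1=O
F2 | step 10 | (S)-4-benzyl-3-{(2S,3S)-3-[2,6-bis(methoxymethoxy)-4-(triisopropylsilyloxy)phenyl]-3-hydroxy-2-[2-(2-methylbut-3-yn-2-yloxy)-4-(triisopropylsilyloxy)phenyl]propanoyl}oxazolidin-2-one | O=C([C@H]([C@H](O)c1c(OCOC)cc(O[Si](C(C)C)(C(C)C)C(C)C)cc1OCOC)c1ccc(O[Si](C(C)C)(C(C)C)C(C)C)cc1OC(C)(C)C#C)N1[C@@H](Cc2ccccc2)COC1=O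
F3 | step 10 | (S)-4-benzyl-3-{(2R)-3-[2,6-bis(methoxymethoxy)-4-(triisopropylsilyloxy)phenyl]-2-[2-(2-methylbut-3-yn-2-yloxy)-4-(triisopropylsilyloxy)phenyl]propanoyl}oxazolidin-2-one | O=C([C@H](Cc1c(OCOC)cc(O[Si](C(C)C)(C(C)C)C(C)C)cc1OCOC)c1ccc(O[Si](C(C)C)(C(C)C)C(C)C)cc1OC(C)(C)C#C)N1[C@@H](Cc2ccccc2)COC1=O
F4 | step 15 | ethyl 2-methyl-2-{[(3R)-3-[2-(2-methylbut-3-yn-2-yloxy)-4-(triisopropylsilyloxy)phenyl]-7-(triisopropylsilyloxy)chroman-5-yl]oxy}propanoate | CCOC(=O)C(C)(C)Oc1cc(O[Si](C(C)C)(C(C)C)C(C)C)cc2c1C[C@H](c1ccc(O[Si](C(C)C)(C(C)C)C(C)C)cc1OC(C)(C)C#C)CO2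
F5 | step 15 | 2-methyl-2-{[(3R)-3-[2-(2-methylbut-3-yn-2-yloxy)-4-(triisopropylsilyloxy)phenyl]-7-(triisopropylsilyloxy)chroman-5-yl]oxy}propanal | O=CC(C)(C)Oc1cc(O[Si](C(C)C)(C(C)C)C(C)C)cc2c1C[C@H](c1ccc(O[Si](C(C)C)(C(C)C)C(C)C)cc1OC(C)(C)C#C)CO2
F6 | step 16 | (3R)-5-methoxy-6-(3-methylbut-2-en-1-yl)-3-[2-(2-methylbut-3-yn-2-yloxy)-4-(triisopropylsilyloxy)phenyl]-7-(triisopropylsilyloxy)chroman | COc1c(CC=C(C)C)c(O[Si](C(C)C)(C(C)C)C(C)C)cc2c1C[C@H](c1ccc(O[Si](C(C)C)(C(C)C)C(C)C)cc1OC(C)(C)C#C)CO2
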